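The target is cut across its pyran ring (O1, C2, C3, C4, C4a, C8a; chromene numbering) at O1–C2 and C3–C4. Because C8a is a ketone carbon whose enol oxygen O1 carries the gem-dimethyl carbon C2, the ring equals the heterodiene O=C8a–C4a=C4 plus 2-methylpropene. One inverse-demand hetero-Diels–Alder reaction forms both bonds and the dihydropyran. An ethoxy group carried on C4 then leaves as ethanol, giving C3=C4 without an oxidant. The cycloaddition precursor is the ethoxymethylidene derivative of the benzoyl gem-diprenyl cyclohexanetrione, whose ring is built by a double Claisen condensation of diethyl diprenylmalonate with benzoylacetone.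

Key step: step 4

Remark on tautomers and geometry: chromene numbering is used for ring positions throughout. Compounds 7, 10, 12 and 13 are drawn with the enol hydroxyl on C7, hydrogen-bonded to the benzoyl carbonyl, so C5 is a cross-conjugated carbonyl and not an enol. The push–pull C4a=C4 bond of 10 is assumed to equilibrate between E and Z (Z drawn).

Remark on the precursor design: 10 is used with the C7 enol unprotected, because that chelated enol is what makes C5=O a vinylogous acid carbonyl and leaves C8a=O as the only ketone-like heterodiene carbonyl. The final elimination uses a weak pyridinium acid, since a strong acid could cyclise a C8 prenyl group onto the C7 enol oxygen.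

Step 1
Reactants: 1 diethyl malonate; 2 1-bromo-3-methylbut-2-ene
Product: 4 diethyl 2,2-bis(3-methylbut-2-enyl)propanedioate, via monoprenyl malonate 3 (not isolated)
Conditions: NaH (2.3 equiv), 2 (2.3 equiv), THF–DMF, 0 °C to rt
Reagents that add atoms: none
Why: Double malonic ester alkylation (SN2 at the primary allylic bromide by the soft sodiomalonate, twice) should fix the gem-diprenyl carbon, the later C8, with no regiochemical ambiguity.

Step 2
Reactants: 4 diethyl 2,2-bis(3-methylbut-2-enyl)propanedioate; 5 1-phenylbutane-1,3-dione
Product: 7 2-benzoyl-3-hydroxy-4,4-bis(3-methylbut-2-enyl)cyclohex-2-ene-1,5-dione, via open-chain triketo ester 6 (not isolated)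
Conditions: NaH (5 equiv), 1,2-dimethoxyethane, reflux; then 1 M HCl, 0 °C
Reagents that add atoms: none
Why: Claisen acylation of the benzoylacetone dianion at its terminal carbon by the non-enolisable ester, followed by a Dieckmann-type intramolecular Claisen closure of the internal diketone carbon onto the second ester, should give the six-membered trione, because the quaternary malonate carbon blocks every aldol alternative, ethoxide reopens any O-acylated lactone, and the trione leaves the equilibrium as its stabilised enolate.

Step 3
Reactants: 7 2-benzoyl-3-hydroxy-4,4-bis(3-methylbut-2-enyl)cyclohex-2-ene-1,5-dione; 8 triethyl orthoformate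
Product: 10 (6Z)-2-benzoyl-6-(ethoxymethylidene)-3-hydroxy-4,4-bis(3-methylbut-2-enyl)cyclohex-2-ene-1,5-dione, via diethoxymethyl trione 9 (not isolated)
Conditions: 8 (4 equiv), Ac2O (3 equiv), 95 °C; evaporated and used crude under anhydrous conditions
Reagents that add atoms: none
Why: Orthoester condensation of a 1,3-dione (ethoxymethylenation): diethoxymethyl acetate formed in the flask should attack the only remaining enolisable ring carbon, the CH2 between the two carbonyls (later C4a), and loss of ethanol gives the push–pull ethoxymethylidene, with excess orthoformate keeping 10 from being captured by a second molecule of 7.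

Step 4
Reactants: 10 (6Z)-2-benzoyl-6-(ethoxymethylidene)-3-hydroxy-4,4-bis(3-methylbut-2-enyl)cyclohex-2-ene-1,5-dione; 11 2-methylpropene
Product: 12 racemic 6-benzoyl-4-ethoxy-7-hydroxy-2,2-dimethyl-8,8-bis(3-methylbut-2-enyl)-3,4-dihydro-2H-chromen-5(8H)-one (the 4S enantiomer is drawn)
Conditions: 11 (about 20 equiv, condensed), Yb(OSO2CF3)3 (10 mol %), anhydrous CH2Cl2, sealed tube, 0 °C to rt
Reagents that add atoms: none
Why: Bound to the ytterbium salt, 10 should react as the ring-locked s-cis 1-oxadiene O=C8a–C4a=C4 in an inverse-electron-demand oxa-Diels–Alder reaction that is concerted but strongly asynchronous: the CH2 end of 2-methylpropene bonds to the electrophilic C4 while charge builds on the tertiary carbon, which O8a then captures, so only the 2,2-dimethyl orientation can arise. The closest known chemistry is the hetero-Diels–Alder reaction of alkoxymethylidene and alkylidene 1,3-diones with enol ethers and of methylidene triones from dearomatised acylphloroglucinols with non-activated terpene alkenes; a donor-substituted oxadiene paired with a simple 1,1-dialkylalkene sits at the edge of that scope, which is why the risk of the route is placed here. The dihydropyran ring closes in the intermolecular [4+2] event itself, C3–C4 leading and O1–C2 following as a six-membered capture of the incipient tertiary cation by the enolate-type O8a. The single new stereocenter C4 is formed without control as a racemate and disappears in step 5. The step needs closure through O8a and not O5: C5=O is conjugated to two donors (the chelated C7 enol and the ethoxyvinyl unit), so it is the most Lewis-basic oxygen, binds the metal and acts as the acceptor, whereas C8a=O next to the quaternary C8 is the only ketone-like heterodiene carbonyl, and closure through O8a also preserves the cross-conjugated 2-acyl-3-hydroxyenone pattern that 4,4-dialkyl acyl triones prefer. Competition from the prenyl alkenes should be held back by the large excess of the unhindered CH2 terminus of 2-methylpropene and by geometry, since attack of a C8 prenyl group on C4 within the same molecule would require a bridgehead double bond.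

Step 5
Reactants: 12 racemic 6-benzoyl-4-ethoxy-7-hydroxy-2,2-dimethyl-8,8-bis(3-methylbut-2-enyl)-3,4-dihydro-2H-chromen-5(8H)-one
Product: 13 6-benzoyl-7-hydroxy-2,2-dimethyl-8,8-bis(3-methylbut-2-enyl)-2H-chromen-5(8H)-one (target, CNP0138894.0)
Conditions: pyridinium p-toluenesulfonate (10 mol %), toluene, 70 °C
Reagents that add atoms: none
Why: E1 elimination of a vinylogous acetal: the weak acid should ionise the C4–OEt bond to the O1-stabilised allylic oxocarbenium ion, and loss of a C3 proton gives the conjugated 2H-pyran, while the acid is too weak to cyclise a prenyl group onto the C7 enol.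

Compound list
1 | diethyl malonate (diethyl propanedioate) | CCOC(=O)CC(=O)OCC | starting material
2 | 1-bromo-3-methylbut-2-ene | CC(C)=CCBr | starting material
3 | diethyl 2-(3-methylbut-2-enyl)propanedioate | CCOC(=O)C(CC=C(C)C)C(=O)OCC | intermediate (not isolated)
4 | diethyl 2,2-bis(3-methylbut-2-enyl)propanedioate | CCOC(=O)C(CC=C(C)C)(CC=C(C)C)C(=O)OCC | intermediate
5 | 1-phenylbutane-1,3-dione | CC(=O)CC(=O)c1ccccc1 | starting material
6 | ethyl 2,2-bis(3-methylbut-2-enyl)-3,5,7-trioxo-7-phenylheptanoate | CCOC(=O)C(CC=C(C)C)(CC=C(C)C)C(=O)CC(=O)CC(=O)c1ccccc1 | intermediate (not isolated)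
7 | 2-benzoyl-3-hydroxy-4,4-bis(3-methylbut-2-enyl)cyclohex-2-ene-1,5-dione (enol tautomer of 2-benzoyl-4,4-diprenylcyclohexane-1,3,5-trione) | O=C1CC(=O)C(CC=C(C)C)(CC=C(C)C)C(O)=C1C(=O)c1ccccc1 | intermediate
8 | triethyl orthoformate | CCOC(OCC)OCC | starting material
9 | 2-benzoyl-6-(diethoxymethyl)-3-hydroxy-4,4-bis(3-methylbut-2-enyl)cyclohex-2-ene-1,5-dione (C6 enolisable, configuration undefined) | CCOC(OCC)C1C(=O)C(C(=O)c2ccccc2)=C(O)C(CC=C(C)C)(CC=C(C)C)C1=O | intermediate (not isolated)
10 | (6Z)-2-benzoyl-6-(ethoxymethylidene)-3-hydroxy-4,4-bis(3-methylbut-2-enyl)cyclohex-2-ene-1,5-dione | CCO/C=C1\C(=O)C(C(=O)c2ccccc2)=C(O)C(CC=C(C)C)(CC=C(C)C)C1=O | intermediate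
11 | 2-methylpropene | CC(C)=C | starting material
12 | 6-benzoyl-4-ethoxy-7-hydroxy-2,2-dimethyl-8,8-bis(3-methylbut-2-enyl)-3,4-dihydro-2H-chromen-5(8H)-one, racemic, 4S enantiomer drawn | CCO[C@H]1CC(C)(C)OC2=C1C(=O)C(C(=O)c1ccccc1)=C(O)C2(CC=C(C)C)CC=C(C)C | intermediate
13 | 6-benzoyl-7-hydroxy-2,2-dimethyl-8,8-bis(3-methylbut-2-enyl)-2H-chromen-5(8H)-one (no stereocenter) | CC(C)=CCC1(CC=C(C)C)C(O)=C(C(=O)c2ccccc2)C(=O)C2=C1OC(C)(C)C=C2 | target

Total step count: 5. Longest linear sequence: 5 steps (steps 1 to 5, from diethyl malonate).

Steps most likely to fail

Step 4. The donor-substituted oxadiene may react too slowly with the unactivated alkene. The alkene may undergo cationic oligomerisation. Ring closure may also leak through O5. The fallback sets out from 7 and uses the established Knoevenagel condensation and oxa-6π electrocyclisation route to 2,2-dimethyl-2H-pyrans. Trione 7 would be heated with 3-methylbut-2-enal and catalytic ethylenediammonium diacetate in toluene at 80 °C. Condensation at C4a should give the 1-oxatriene 2-benzoyl-3-hydroxy-6-(3-methylbut-2-enylidene)-4,4-bis(3-methylbut-2-enyl)cyclohex-2-ene-1,5-dione F1. F1 should close reversibly through the C8a oxygen, so the more stable cross-conjugated isomer is expected to accumulate. The fallback comes back to the route at 13 and bypasses 10 and 12.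

Step 2. The sequence may stall after the first acylation. Ring closure at the hindered neopentyl-type ester may be slow. Ethoxide may cleave an ethoxycarbonyl group from 4 by a retro-Claisen reaction. The fallback sets out from 4 and raises the electrophile to the acid chloride level. Saponification with KOH in aqueous ethanol at reflux and cold acidification would give 2,2-bis(3-methylbut-2-enyl)propanedioic acid F2. 1-Chloro-N,N,2-trimethylprop-1-en-1-amine in CH2Cl2 at 0 °C would convert it, without HCl, into 2,2-bis(3-methylbut-2-enyl)propanedioyl dichloride F3. Slow addition of F3 to the dilithio dianion of 5 (LiN(iPr)2, 3 equiv, THF, −78 °C) should acylate the terminal carbon to give 2,2-bis(3-methylbut-2-enyl)-3,5,7-trioxo-7-phenylheptanoyl chloride F4. On warming, F4 should close at the central diketone carbon. The fallback comes back to the route at 7.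

Step 3. The electrophilic product may be captured by unreacted trione to give a methine-bridged dimer. The enols may be acetylated. The ethoxymethylidene group may hydrolyse on isolation. The fallback sets out from 7 and runs a three-component domino reaction. 7, 8 and excess 11 would be combined with Yb(OSO2CF3)3 in CH2Cl2 in a sealed tube, so that 10 forms slowly and is trapped by the alkene as it appears, without acetic anhydride and without isolation. The fallback comes back to the route at 12 and makes no compound outside the compound list (F0).

Further compounds
F1 | step 4 | 2-benzoyl-3-hydroxy-6-(3-methylbut-2-enylidene)-4,4-bis(3-methylbut-2-enyl)cyclohex-2-ene-1,5-dione | CC(C)=CC=C1C(=O)C(C(=O)c2ccccc2)=C(O)C(CC=C(C)C)(CC=C(C)C)C1=O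
F2 | step 2 | 2,2-bis(3-methylbut-2-enyl)propanedioic acid | CC(C)=CCC(CC=C(C)C)(C(=O)O)C(=O)O
F3 | step 2 | 2,2-bis(3-methylbut-2-enyl)propanedioyl dichloride | CC(C)=CCC(CC=C(C)C)(C(=O)Cl)C(=O)Cl
F4 | step 2 | 2,2-bis(3-methylbut-2-enyl)-3,5,7-trioxo-7-phenylheptanoyl chloride | CC(C)=CCC(CC=C(C)C)(C(=O)Cl)C(=O)CC(=O)CC(=O)c1ccccc1
F0 | step 3 | none | none
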